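Its constants are assumed; the result is computed.

A closed, stirred flask at constant volume holds Z, J and X: X gives G, G and Z give the living end L, and J takes L away.

in all of them: Z 0.50 mM; J 0.0150 mM; X 5 mol%; time 20 s

| flask | temperature |
|---|---|
| dusk | 60 °C |
| winter | 45 °C |

    Z + L → E + L, rate k1*[L]*[Z] (k1 = 20000 L mol⁻¹ s⁻¹, Ea1 = 18.0 kJ mol⁻¹)
    X → G (k2 = 0.19 s⁻¹, Ea2 = 90.0 kJ mol⁻¹)
    L + J → L.J (k3 = 19000 L mol⁻¹ s⁻¹, Ea3 = 33.0 kJ mol⁻¹)
    Z + E → Z.E (k4 = 850 L mol⁻¹ s⁻¹, Ea4 = 37.0 kJ mol⁻¹)
    Z + G → L + E (k5 = 2300 L mol⁻¹ s⁻¹, Ea5 = 41.0 kJ mol⁻¹)
    (constants at 60 °C)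

1. which flask leads in amount of E, in percent of the Z charged ("all alike" within 1.5 percentage points) (dusk / winter / all alike)
2. how much E is there at the end, in percent of the Z charged: dusk
3. how much E is there at the end, in percent of the Z charged: winter

- in percentages every species weighs as the Z in it: one Z.E counts as two
- the list of constants is for 60 °C, to be carried to other temperatures by the activation energies

The first question is what stops E. Leaving aside the one E that each G gives, E is made at kP[L][Z] and used at kC[E][Z], where kP and kC are the constants of Z + L and Z + E. [Z] stands in both rates, so with [L] held, E heads for H = (kP/kC)[L], with kP/kC at 23.5 in dusk and 32.5 in winter.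

The second question is what [L] to freeze. With Z at its charge, Z in dusk takes up G at 1.15 s⁻¹, faster than X gives it at 0.19 s⁻¹, and Z in winter takes it up at 0.572 s⁻¹, faster than X gives it at 0.0411 s⁻¹, so in this reckoning G is taken to pass straight on to L. L is then fed from the X charged, Xc = 0.0250 mM, with constant kX, and drained by J with constant a, J frozen at its charge. In dusk a is 0.285 s⁻¹. In winter a is 0.163 s⁻¹ and kX is 0.0411 s⁻¹. Two first-order steps in series peak at Xc(kX/a)^(a/(a−kX)), which gives 0.00741 mM in dusk and 0.00397 mM in winter.

So H is 0.174 mM in dusk and 0.129 mM in winter: the ceiling of E, the level at which E is made as fast as it is used. Winter's ratio is larger and its [L] smaller, and its ceiling is lower.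

The third question is how far E climbs before Z is used. Dividing the two rates gives dE/dZ = −(H−E)/(H+E), and once the Z charged, Zc, is used up, E stands short of H by about the fraction exp(−(Zc/H+1)/2). That gives 29.8% in dusk and 23.5% in winter, so dusk leads. Near the ceiling Z falls pseudo-first-order with constant 2kC·H, a half-life of 5.93 s in winter. Run from the start, this count has winter still holding 9.65% of its Z at 20 s, while the figure above takes Z as used up, so the winter figure leans high.

The forecast, with numbers of its own, gives 29% for dusk and 21.5% for winter: “Dusk leads.”

The flask gives 29.6% in dusk and 22.2% in winter, so dusk leads. At 20.0 s winter makes E 1.27 times as fast as it uses it, with 22% of its Z left. Its ceiling of 25.8% of the Z charged stands against 23.6% of E at 200 s. With J at 0.025 mM and all else as in winter, the ceiling drops to 0.0880 mM and the reckoned E to 17.0%; that flask holds 16.2% of E at 20.0 s.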